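Follow one rate through these flasks, the rate at which target is made, and leave the concentrations aside.

    substrate ⇌ intermediate A (K1 = 0.43, k1 = 0.012 s⁻¹)
    intermediate A ⇌ intermediate B (K2 = 45, k2 = 0.031 s⁻¹)
    reagent + intermediate A → target (k3 = 5.6 M⁻¹ s⁻¹)
    intermediate A → intermediate C (k4 = 0.020 s⁻¹)
    intermediate C → side product (k5 = 0.058 s⁻¹)
    intermediate A → side product (k6 = 0.0025 s⁻¹)
    target ⇌ isomer of the product (K7 = 0.61, k7 = 0.0082 s⁻¹)

| flask | substrate | reagent | time | remark |
|---|---|---|---|---|
| ochre | 42 mM | 25.2 mM | 80 s | a closed flask charged with all of it at once and left for 80 s |
| violet | 42 mM | 25.2 mM (fed, over 80.0 s) | 80 s | a stirred flask in which reagent is dosed at a steady rate over 80.0 s without added volume, worked up at 80 s |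
| red | 42 mM | 25.2 mM |  | a single well-mixed tank run continuously and read at steady state, 80 s in it on average |
| grey | 42 mM (fed, over 80.0 s) | 25.2 mM | 80 s | all but substrate at the start; substrate goes in evenly over 80.0 s, the run ends at 80 s |

- the set-up with the highest amount of target at the outlet or at the end, in percent of the substrate put in ("none" if the first two lie within 2 percentage points) (ochre / violet / red / grey / none)
- amount of target at the outlet or at the end, in percent of the substrate put in, ochre
- amount of target at the outlet or at the end, in percent of the substrate put in, violet
- amount of target at the outlet or at the end, in percent of the substrate put in, red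
- amount of target at the outlet or at the end, in percent of the substrate put in, grey

- the stated concentrations are those of everything mixed, before any reaction; amounts are the same in each set-up
- the feed brings no volume worth counting
- run time (ochre): 80 s

Take ochre. Substrate opens to intermediate A at 0.012 s⁻¹, and intermediate A then has a choice. Reagent catches it at k3[reagent], a pseudo-first-order rate of 0.141 s⁻¹ at the charge, while the steps to intermediate B, intermediate C and side product together leak it at 0.0535 s⁻¹. Divide that leak by 5.6 M⁻¹ s⁻¹ and you have the half-capture level, the [reagent] at which catching equals leaking: 9.55 mM. The capture share, the part of what goes forward that reagent catches, is [reagent]/([reagent] + half-capture level), so 72.5% at the start. Intermediate A also returns to substrate at 0.0279 s⁻¹, slower than the catch, which leaves a forward passage of 0.0105 s⁻¹. So target starts at 0.00761 s⁻¹ of the substrate charge, and unslowed over 80 s that gives 60.9%.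

Two things slow it. Substrate wears away at the passage rate, a factor 0.432 by the end, or −0.365 in powers of ten. Reagent goes too: the charge ratio 60.0% lies inside the range of the capture share, so I let [reagent] fall by that same factor. The share then ends at 53.3%, a further factor 0.734, or −0.134. Adding the logarithms gives −0.499, so the end rate is 0.00241 s⁻¹. The logarithmic mean of the two rates over the run makes 36.2%. Target also turns to isomer of the product at 0.0082 s⁻¹ and comes back at 0.01344 s⁻¹, so the pair relaxes at 0.0216 s⁻¹ toward a target share of 62.1%. Because the end rate lies below the start rate, target is made early, and with an exponential fall between those two rates its mean age at the end is 47.5 s, more than 40.0 s. That age keeps 75.7% of what was made, so I expect ochre near 27.4%. In violet the dosed reagent averages below 0.0126 M, where the share is 56.9%, less than ochre's start, so I put ochre above violet and leave red and grey unreckoned.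

The forecast, holding that “having all the reagent in at the start favours ochre”, names ochre, with 26%, 20.3%, 19.1% and 16.2% in the order asked, its ochre figure lower than mine.

The simulation gives 26.1% for ochre, 18.8% for violet, 19.0% for red and 16.3% for grey, so ochre stands first. In ochre, reagent uses intermediate A 3.3 times as fast as the forward step to intermediate B at 30.8 s and 2.0 times at 80.0 s, when 44% of the reagent is left, which is 11.2 mM against the half-capture level of 9.55 mM and a capture share of 53.9%. In ochre left until 2.5 min, reagent stands at 26.0% of its charge, the capture share at 40.7%, and target at 30.7%.

The constants used here belong to no real substance; the rest is arithmetic.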